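The easy step came first: grey, red, amber and violet share one charge, with activator over substrate at 1.05, so substrate is the limiting reagent if the two react one to one.

| flask | substrate | activator | temperature | remark | time |
|---|---|---|---|---|---|
| cedar | 0.055 M | 0.116 M | 12 °C | run made earlier |  |
| elm | 0.083 M | 0.116 M | 62 °C | run made earlier |  |
| grey | 0.11 M | 0.116 M | 50 °C |  | 2.0 h |
| red | 0.11 M | 0.116 M | −10 °C |  | 2.0 h |
| amber | 0.11 M | 0.116 M | 80 °C |  | 2.0 h |
| violet | 0.11 M | 0.116 M | 20 °C |  | 2.0 h |

cedar run (percent of the substrate charged)

| time / h | ring / % |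
|---|---|
| 1.33 | 0.8 |
| 2.50 | 0 |
| 6.00 | 1.4 |
| 15.0 | 3.1 |

elm run (percent of the substrate charged)

| time / min | ring / % |
|---|---|
| 20.0 | 16.8 |
| 40.0 | 36.7 |
| 60.0 | 48.6 |
| 80.0 | 56.7 |

(standard deviation of a reading: 1 percentage point)

1. the flask that comes out highest in amount of ring, in percent of the substrate charged, or "all alike" when all lie within 1.5 percentage points (grey / red / amber / violet / all alike)
2. ring at the end, in percent of the substrate charged, grey
3. ring at the end, in percent of the substrate charged, red
4. ring at the end, in percent of the substrate charged, amber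
5. ring at the end, in percent of the substrate charged, violet

I took the rate as k·[substrate]·[activator], with k the rate constant. The last elm reading, integrated, gave k = 7.20 M⁻¹ h⁻¹ at 62 °C. In cedar, activator stood in excess, so I read it as pseudo-first-order: its last reading gave 0.0178 M⁻¹ h⁻¹ at 12 °C. Those two set an activation energy, Ea, of 95.4 kJ mol⁻¹.

Then I needed a clock. I defined τ = 1/(k·c), with c the substrate charge: the time in which a nearly equal charge gets half way, so that the converted fraction is t/(t+τ). For amber, k came to 41.2 M⁻¹ h⁻¹. That gave τ = 13.2 min, and this τ was shorter than the 2.0 h allowed. Amber therefore came to 90.1%. Grey, with τ = 4.50 h, came to 30.8%. Violet, with τ = 170 h, came to 1.16%. Red, colder still, came to 0.0136%.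

The weak link was cedar's small reading, which carries a scatter of 1 percentage point. Reforged with that reading one standard deviation higher, amber's τ lengthened to 14.4 min, and amber still came to 89.3%.

The forecast named amber, with red at 0.02%, violet at 1.3%, grey at 32% and amber at 92% (75% to 97%), this amber figure standing above mine, and warned: “Amber should be highest, unless an unseen loss or equilibrium appears at 80 °C, which is extrapolated.”

The flasks gave amber highest: amber 81.1%, grey 29.9%, violet 0.418%, red 0%.

    substrate + activator → activated form (k = 46.0 M⁻¹ h⁻¹, Ea = 74.0 kJ mol⁻¹)
    substrate + activated form → side product (k = 3.90 M⁻¹ h⁻¹, Ea = 64.0 kJ mol⁻¹)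
    activated form → ring (k = 0.320 h⁻¹, Ea = 92.0 kJ mol⁻¹)
    substrate + activated form → open dimer (k = 4.60 M⁻¹ h⁻¹, Ea = 82.0 kJ mol⁻¹)
    substrate ⇌ dormant form (K = 2.70, k = 0.450 h⁻¹, Ea = 104 kJ mol⁻¹, ΔH = 1.00 kJ mol⁻¹)
    (constants at 50 °C)

Amber's 2.0 h was 9.09 of my clocks, and its ring stood 9 points below my figure, with substrate down to 0.136% and ring at 82.0% after 20.0 h. A neighbour of amber, charged with 0.029 M of activator, had the same substrate charge and so the same τ, but at one to one its activator allowed ring at 26.4% of the substrate. That neighbour ended with activator at 0% and ring at 17.5%. Open dimer and side product each hold two substrate units; in that neighbour, with activated form at 0%, ring plus half their percentages came to 26.4%.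

The data come from a simulation for substances that don't exist; the scatter is artificial.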